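Late in the blue run, the flask asked about and followed so far, the target stood at 14.9% and the other capture product at 74.3% of the substrate charged, on average over the readings from 60.0 min on.

in all of them: substrate 0.10 M

| flask | first nucleophile | solid second nucleophile | remark | time |
|---|---|---|---|---|
| blue | 0.10 M | 0.20 M | the very flask that is asked about, followed so far |  |
| red | 0.10 M | 0.30 M | run made earlier |  |
| flask | 0.100 M | 0.200 M |  | 5.0 h |

- blue (time / min: target / %, other capture product / %): 8.00: 15.0, 40.3; 25.0: 15.2, 70.7; 40.0: 14.8, 73.7; 60.0: 14.7, 74.2; 90.0: 15.1, 74.7; 120: 14.9, 74.0
- red (time / h: target / %, other capture product / %): 0.250: 15.5, 60.1; 0.500: 14.6, 72.3; 0.833: 14.3, 74.4; 1.33: 14.0, 75.1; 2.00: 14.4, 74.9; 4.00: 14.4, 75.2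

(scatter of a reading: 0.5 percentage points)

- solid second nucleophile is a solid; its amount is given per volume of the solution
- the numbers in the tables scatter with a standard deviation of 0.5 percentage points
- steps that have been proposed: substrate -> intermediate; 2 first nucleophile -> self-condensation product; target <-> isomer of the product; second nucleophile + intermediate -> other capture product; solid second nucleophile <-> second nucleophile; first nucleophile + intermediate -> target
- at the start none of the solid second nucleophile is in solution

1. ratio of target to other capture product at 5.0 s
2. ratio of target to other capture product at 5.0 min
3. ratio of target to other capture product at 5.0 h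
4. which of target and other capture product there is more of at 5.0 h

I kept a ledger of the substrate charged, the quantity against which the readings are given in percent. By the proposed steps each mole of it passes through the intermediate and ends as target, as other capture product, or as isomer of the product by way of the target. Self-condensation spends first nucleophile and takes no substrate. The isomer was not measured, so its entry is the gap that closes the books, 10.8%. The target read level from 8.00 min on, so I took the step between target and isomer as equilibrated and reckoned with the isomer per target, the gap divided by the target, 0.725, an apparent equilibrium constant. The red run, with 0.30 M of solid second nucleophile, left a gap of 10.7% over its readings from 1.33 h on, and its other capture product still read 75.2% at 4.00 h. So I committed to a ratio of 0.201 at 5.0 h, with more other capture product than target. For the earlier times I made no reckoning.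

The forecast gave 50 (from 8 to 1000) at 5.0 s, 0.65 (from 0.48 to 0.95) at 5.0 min and 0.197 (from 0.185 to 0.21) at 5.0 h, with other capture product ahead, and it held that “the missing 10% is probably isomer”. Its late ratio is lower than mine.

The flask gave 201 at 5.0 s, 4.02 times the forecast's value, then 0.666 at 5.0 min and 0.201 at 5.0 h, with 15.0% target against 74.6% other capture product, so other capture product led.

    substrate → intermediate (k = 0.130 min⁻¹)
    2 first nucleophile → self-condensation product (k = 14.0 L mol⁻¹ min⁻¹)
    target ⇌ isomer of the product (K = 0.690, k = 0.590 min⁻¹)
    second nucleophile + intermediate → other capture product (k = 2800 L mol⁻¹ min⁻¹)
    solid second nucleophile ⇌ second nucleophile, rate k5*(cs5 - [second nucleophile]) while solid is left; crystals form when [second nucleophile] > cs5 (solubility = 15.0 mM, k = 0.710 min⁻¹)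
    first nucleophile + intermediate → target (k = 3000 L mol⁻¹ min⁻¹)

With the flask's target, the isomer per target 0.725 closes the books at 74.1% other capture product, against the 74.6% it held. The neighbouring flask had c(substrate) 0.040 M, with the other charges as in the recipe, which made 2.50 equiv of first nucleophile, and its target ended at 20.2%. The same reckoning gives 14.6% isomer and 65.2% other capture product. That flask held 13.9% isomer and 65.9% other capture product, a ratio of 0.306.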